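| flask | solid substrate | gas | remark | time |
|---|---|---|---|---|
| Sunday's | 1.1 M | 120 mM (held) | the very flask that is asked about, followed so far |  |
| Wednesday's | 0.55 M | 120 mM (held) | run made earlier |  |
| flask | 1.1 M | 120 mM (held) |  | 3.0 h |

- Sunday's (time / min: target / %, solid product / %): 5.00: 2, 0; 12.0: 7, 1; 25.0: 10, 0; 40.0: 16, 7
- Wednesday's (time / h: target / %, solid product / %): 0.833: 40, 20; 1.50: 55, 37; 2.50: 65, 50; 3.00: 65, 49

(scatter of a reading: 2 percentage points)

* the target and solid product together standing at 3.0 h, as a percentage of the solid substrate charged
* concentration of dissolved substrate in solution at 3.0 h, in percent of saturation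

- for target the solid product is counted in
- as a solid, counted per litre of solution: solid substrate, solid product
- at the start none of the solid substrate is in solution
- at the start none of the gas is in solution
- dissolved substrate means what is dissolved; the solid is not counted in it

- Hold two times against each other for Sunday's flask: the 3.0 h asked about, and the time its charge needs to reach the yield at which Wednesday's run levelled off.
- Wednesday's run read 65% and 65% of target (solid product counted in) at its last two readings, so we take the reading 65.0% as the ceiling Y.
- Up to the first solid-product reading above scatter, target makes a mean r = 0.264 M h⁻¹ in Sunday's run and 0.264 M h⁻¹ in Wednesday's, equal as read, so we read the rate as zero-order in the charge.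
- Sunday's flask has 2.71 h as its fill time τ, the ceiling Y times the charge over r, so t/τ, with t the time asked, is 1.11.
- Wednesday's run, with half the charge, has τ = 1.35 h, and its 1.50 h reading sits at that same t/τ with 55%, its mean rate since the reading before down to 0.124 M h⁻¹.
- Sunday's flask has twice the charge behind the same r, so we expect its rate to hold longer and commit to about 60.0%, between that reading and the ceiling.
- We expect dissolved substrate in Sunday's flask to be falling by then, and commit to no figure.
- The forecast gives 69% for the yield and 92% of saturation for dissolved substrate; of Wednesday's plateau it says: “I read this as equilibrium, not a stall”. Its yield stands above our ceiling.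

- Sunday's flask gives 61.7%, which is 94.9% of the ceiling, and dissolved substrate at 16.0% of saturation.

    solid substrate ⇌ dissolved substrate, rate k1*(cs1 - [dissolved substrate]) while solid is left; crystals form when [dissolved substrate] > cs1 (solubility = 0.470 M, k = 0.00197 s⁻¹)
    dissolved substrate + reagent → target (k = 0.00230 M⁻¹ s⁻¹)
    dissolved substrate + target → side product (k = 5.49 × 10⁻⁴ M⁻¹ s⁻¹)
    solid product ⇌ target, rate k4*(cs4 - [target]) while solid is left; crystals form when [target] > cs4 (solubility = 0.0950 M, k = 0.00533 s⁻¹)
    gas ⇌ reagent, rate k5*(csat - [reagent]) (kL = 0.0682 s⁻¹)

- At 3.00 h Sunday's flask holds 0% solid substrate and 6.83% dissolved substrate, in percent of the charge. The neighbour flask with 0.44 M of solid substrate has τ = 1.08 h, so its 3.0 h is t/τ = 2.78, and it stands at 68.2%.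

The numbers in the tables stem from a simulated flask for substances that don't exist; scatter was added.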